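**Retrosynthetic overview**
1. Target ⇐ methyl ester tris-silyl ether 22, by HF desilylation and enzymatic ester hydrolysis (the β-hydroxy ketone does not tolerate base).
2. C7–C8 bond: trans-selective alkylation of a regiodefined cyclopentanone enolate (from silyl enol ether 19) with the (Z)-allylic iodide 17, whose Z-alkene comes from a Wittig reaction.
3. C12–C13 bond (new step): nickel-catalysed reductive conjugate alkylation of (R)-4-silyloxycyclopentenone 18 with the lower-chain bromide 10, anti to the silyloxy group.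
4. Lower chain 10: C16–C17 bond by acetoacetate dianion alkylation with an iodide from (R)-butane-1,3-diol (C19), and C15 by Noyori hydrogenation of the β-keto ester.
5. Ring order: the only ring, the cyclopentanone, is not built; it is carried in as enone 18, and both chains are attached to it (C12 first, then C8).

Assumption: the target is read as 13,14-dihydro-19(R)-hydroxy-PGE2, (5Z,8R,11R,12R,15S,19R). Prostaglandin numbering is used for positions (C1 acid carbon, C9 ketone, C11 ring carbinol, C8 and C12 the ring carbons that bear the chains, C15 and C19 the side-chain carbinols). TBS = tert-butyldimethylsilyl, TES = triethylsilyl. Compounds 1, 4, 11, 12 and 18 are taken as commercial.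

**Lower chain (C13–C20)**

Step 1
Reactants: 1 (R)-butane-1,3-diol
Product: 2 (R)-4-iodobutan-2-ol
Conditions: PPh3 (1.1 equiv), I2 (1.1 equiv), imidazole (1.5 equiv), CH2Cl2, 0 °C
Reagents that add atoms: iodine, II
Why: Appel-type iodination, in which the alkoxyphosphonium ion forms and is displaced (SN2) much faster at the unhindered primary hydroxyl, so the secondary carbinol centre (future C19, R) is untouched.

Step 2
Reactants: 2 (R)-4-iodobutan-2-ol
Product: 3 (R)-tert-butyl[(4-iodobutan-2-yl)oxy]dimethylsilane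
Conditions: TBSOTf (1.1 equiv), 2,6-lutidine (1.5 equiv), CH2Cl2, −78 → 0 °C
Reagents that add atoms: tert-butyldimethylsilyl trifluoromethanesulfonate (TBSOTf), CC(C)(C)[Si](C)(C)OS(=O)(=O)C(F)(F)F
Why: Silyl ether formation with a silyl triflate and a hindered, non-nucleophilic base is fast at low temperature and leaves the primary iodide alone.

Step 3
Reactants: 4 methyl acetoacetate; 3 (R)-tert-butyl[(4-iodobutan-2-yl)oxy]dimethylsilane
Product: 6 methyl (7R)-7-[(tert-butyldimethylsilyl)oxy]-3-oxooctanoate, via acetoacetate dianion 5 (not isolated)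
Conditions: 4 (1.3 equiv), NaH (1.4 equiv), THF, 0 °C; n-BuLi (1.35 equiv), 0 °C; 3 (1.0 equiv), 0 °C → rt; AcOH quench
Reagents that add atoms: none
Why: Weiler dianion alkylation, in which the more basic terminal carbanion of the acetoacetate dianion displaces the primary iodide (SN2) and forms the C16–C17 bond without touching the stereocentre.

Step 4
Reactants: 6 methyl (7R)-7-[(tert-butyldimethylsilyl)oxy]-3-oxooctanoate
Product: 7 methyl (3S,7R)-7-[(tert-butyldimethylsilyl)oxy]-3-hydroxyoctanoate
Conditions: H2 (50 atm), RuCl2[(S)-BINAP] (0.5 mol%), MeOH, 50 °C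
Reagents that add atoms: none
Why: Noyori asymmetric hydrogenation of a β-keto ester, in which chelation of the keto ester to the (S)-BINAP ruthenium hydride fixes the face of hydride delivery and gives the 3S alcohol (future C15) under catalyst control, the remote C7 centre having no influence.

Step 5
Reactants: 7 methyl (3S,7R)-7-[(tert-butyldimethylsilyl)oxy]-3-hydroxyoctanoate
Product: 8 methyl (3S,7R)-3,7-bis[(tert-butyldimethylsilyl)oxy]octanoate
Conditions: TBSCl (1.3 equiv), imidazole (2.5 equiv), DMF, rt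
Reagents that add atoms: tert-butyldimethylsilyl chloride (TBSCl), CC(C)(C)[Si](C)(C)Cl
Why: Standard imidazole-promoted silylation of a secondary alcohol under conditions too mild to dehydrate the β-hydroxy ester.

Step 6
Reactants: 8 methyl (3S,7R)-3,7-bis[(tert-butyldimethylsilyl)oxy]octanoate
Product: 9 (3S,7R)-3,7-bis[(tert-butyldimethylsilyl)oxy]octan-1-ol
Conditions: iBu2AlH (2.5 equiv), CH2Cl2, −78 → 0 °C; aq. KNaC4H4O6 (potassium sodium tartrate)
Reagents that add atoms: none
Why: Hydride reduction of the ester to the primary alcohol, to which silyl ethers and both stereocentres are inert.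

Step 7
Reactants: 9 (3S,7R)-3,7-bis[(tert-butyldimethylsilyl)oxy]octan-1-ol
Product: 10 (3S,7R)-1-bromo-3,7-bis[(tert-butyldimethylsilyl)oxy]octane
Conditions: CBr4 (1.3 equiv), PPh3 (1.4 equiv), 2,6-lutidine (0.5 equiv), CH2Cl2, 0 °C
Reagents that add atoms: carbon tetrabromide, BrC(Br)(Br)Br
Why: Appel bromination (SN2 at the primary alkoxyphosphonium carbon) under buffered, neutral conditions that keep the secondary silyl ethers intact.

**Upper chain (C1–C7)**

Step 8
Reactants: 11 (4-carboxybutyl)triphenylphosphonium bromide; 12 [(tert-butyldimethylsilyl)oxy]acetaldehyde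
Product: 14 (5Z)-7-[(tert-butyldimethylsilyl)oxy]hept-5-enoic acid, via carboxylate ylide 13 (not isolated)
Conditions: NaN(SiMe3)2 (2.1 equiv), THF, 0 °C; 12, −78 °C → rt; 1 M HCl to pH 4, 0 °C
Reagents that add atoms: none
Why: Wittig olefination with a non-stabilised ylide under lithium-free conditions goes through the kinetically favoured cis-oxaphosphetane and gives the Z-alkene (future C5–C6 double bond).

Step 9
Reactants: 14 (5Z)-7-[(tert-butyldimethylsilyl)oxy]hept-5-enoic acid
Product: 16 methyl (5Z)-7-hydroxyhept-5-enoate, via (5Z)-7-hydroxyhept-5-enoic acid 15 (not isolated)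
Conditions: TsOH·H2O (10 mol%), MeOH, rt → 40 °C
Reagents that add atoms: methanol, CO
Why: Acidic methanol first solvolyses the primary silyl ether and then esterifies the acid (Fischer esterification), and a primary, non-conjugated allylic alcohol does not ionise under these conditions, so the Z-geometry is kept.

Step 10
Reactants: 16 methyl (5Z)-7-hydroxyhept-5-enoate
Product: 17 methyl (5Z)-7-iodohept-5-enoate
Conditions: PPh3 (1.2 equiv), I2 (1.2 equiv), imidazole (1.5 equiv), CH2Cl2, 0 °C, dark; used at once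
Reagents that add atoms: iodine, II
Why: Appel-type iodination of a primary allylic alcohol by direct SN2 displacement at 0 °C in the dark, which avoids allylic transposition and Z/E isomerisation.

**Coupling and end game**

Step 11
Reactants: 10 (3S,7R)-1-bromo-3,7-bis[(tert-butyldimethylsilyl)oxy]octane; 18 (4R)-4-[(tert-butyldimethylsilyl)oxy]cyclopent-2-en-1-one
Product: 19 (3R,4R)-3-{(3S,7R)-3,7-bis[(tert-butyldimethylsilyl)oxy]octyl}-4-[(tert-butyldimethylsilyl)oxy]-1-(triethylsilyloxy)cyclopent-1-ene
Conditions: 10 (1.0 equiv), 18 (1.5 equiv), NiCl2·glyme (10 mol%), neocuproine (12 mol%), Mn powder (2 equiv), Et3SiCl (1.5 equiv), DMF, 25 °C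
Reagents that add atoms: chlorotriethylsilane (Et3SiCl), CC[Si](Cl)(CC)CC
Why: Proposed new method: nickel-catalysed reductive conjugate alkylation of a γ-silyloxy cyclopentenone, in which neocuproine-ligated zerovalent nickel and Et3SiCl turn 18 into an η3-1-(triethylsilyloxy)allyl nickel chloride on the ring face anti to the C11 silyloxy group, a monovalent nickel species abstracts bromine from 10 to give the primary alkyl radical, this radical is captured at nickel, and C–C reductive elimination from the resulting trivalent nickel at the allyl terminus remote from oxygen delivers the chain from the metal-bearing face, i.e. trans to OTBS (C12–C13 bond formed, C12 set as R), while Mn returns nickel to the zerovalent state and the anti disposition of nickel and OTBS blocks syn β-silyloxy elimination; the closest known reaction type is the nickel-catalysed reductive conjugate addition of primary alkyl bromides to simple enones with chlorosilane trapping, which has not been shown on 4-oxygenated chiral cyclopentenones or used as a diastereoselective fragment coupling.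

Step 12
Reactants: 19 (3R,4R)-3-{(3S,7R)-3,7-bis[(tert-butyldimethylsilyl)oxy]octyl}-4-[(tert-butyldimethylsilyl)oxy]-1-(triethylsilyloxy)cyclopent-1-ene; 17 methyl (5Z)-7-iodohept-5-enoate
Product: 22 methyl (5Z)-7-[(1R,2R,3R)-2-{(3S,7R)-3,7-bis[(tert-butyldimethylsilyl)oxy]octyl}-3-[(tert-butyldimethylsilyl)oxy]-5-oxocyclopentyl]hept-5-enoate, via lithium enolate 20 (not isolated), via triphenyltin enolate 21 (not isolated)
Conditions: MeLi (1.05 equiv), THF, 0 °C → rt; Ph3SnCl (1.05 equiv), −78 °C; HMPA, 17 (3 equiv), −78 → −30 °C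
Reagents that add atoms: none
Why: Regiospecific enolate generation from the silyl enol ether (MeLi attacks silicon), lithium-to-tin transmetalation to a weakly basic enolate that neither equilibrates nor expels the β-silyloxy group, and SN2 alkylation by the allylic iodide on the face anti to the neighbouring C12 chain (the 2,3-trans outcome of the three-component prostaglandin coupling), which sets C8 as R.

Step 13
Reactants: 22 methyl (5Z)-7-[(1R,2R,3R)-2-{(3S,7R)-3,7-bis[(tert-butyldimethylsilyl)oxy]octyl}-3-[(tert-butyldimethylsilyl)oxy]-5-oxocyclopentyl]hept-5-enoate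
Product: 23 methyl (5Z)-7-[(1R,2R,3R)-2-[(3S,7R)-3,7-dihydroxyoctyl]-3-hydroxy-5-oxocyclopentyl]hept-5-enoate
Conditions: HF·pyridine, pyridine, MeCN, 0 °C → rt
Reagents that add atoms: none
Why: Buffered fluoride cleavage of the three secondary TBS ethers under mildly acidic, non-basic conditions that neither dehydrate the β-hydroxy ketone nor epimerise C8.

Step 14
Reactants: 23 methyl (5Z)-7-[(1R,2R,3R)-2-[(3S,7R)-3,7-dihydroxyoctyl]-3-hydroxy-5-oxocyclopentyl]hept-5-enoate
Product: 24 (5Z)-7-[(1R,2R,3R)-2-[(3S,7R)-3,7-dihydroxyoctyl]-3-hydroxy-5-oxocyclopentyl]hept-5-enoic acid (CNP0414125.1)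
Conditions: porcine liver esterase, 0.1 M phosphate buffer pH 7.0, acetone (10% v/v), 30 °C
Reagents that add atoms: water, O
Why: Enzymatic ester hydrolysis at neutral pH avoids the base-induced β-elimination to the cyclopentenone that chemical saponification of PGE esters causes, and no stereocentre is touched.

**Compound list**

1 | (R)-butane-1,3-diol | C[C@@H](O)CCO | starting material
2 | (R)-4-iodobutan-2-ol | C[C@@H](O)CCI | intermediate
3 | (R)-tert-butyl[(4-iodobutan-2-yl)oxy]dimethylsilane | C[C@@H](O[Si](C)(C)C(C)(C)C)CCI | intermediate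
4 | methyl acetoacetate (methyl 3-oxobutanoate) | CC(=O)CC(=O)OC | starting material
5 | acetoacetate dianion (sodium lithium 1-methoxybuta-1,3-diene-1,3-diolate, formed in the flask) | C=C([O-])C=C([O-])OC.[Na+].[Li+] | intermediate
6 | methyl (7R)-7-[(tert-butyldimethylsilyl)oxy]-3-oxooctanoate | C[C@@H](O[Si](C)(C)C(C)(C)C)CCCC(=O)CC(=O)OC | intermediate
7 | methyl (3S,7R)-7-[(tert-butyldimethylsilyl)oxy]-3-hydroxyoctanoate | C[C@@H](O[Si](C)(C)C(C)(C)C)CCC[C@H](O)CC(=O)OC | intermediate
8 | methyl (3S,7R)-3,7-bis[(tert-butyldimethylsilyl)oxy]octanoate | C[C@@H](O[Si](C)(C)C(C)(C)C)CCC[C@H](O[Si](C)(C)C(C)(C)C)CC(=O)OC | intermediate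
9 | (3S,7R)-3,7-bis[(tert-butyldimethylsilyl)oxy]octan-1-ol | C[C@@H](O[Si](C)(C)C(C)(C)C)CCC[C@H](O[Si](C)(C)C(C)(C)C)CCO | intermediate
10 | (3S,7R)-1-bromo-3,7-bis[(tert-butyldimethylsilyl)oxy]octane | C[C@@H](O[Si](C)(C)C(C)(C)C)CCC[C@H](O[Si](C)(C)C(C)(C)C)CCBr | intermediate
11 | (4-carboxybutyl)triphenylphosphonium bromide | OC(=O)CCCC[P+](c1ccccc1)(c1ccccc1)c1ccccc1.[Br-] | starting material
12 | [(tert-butyldimethylsilyl)oxy]acetaldehyde | CC(C)(C)[Si](C)(C)OCC=O | starting material
13 | carboxylate ylide (sodium 5-(triphenylphosphoranylidene)pentanoate, formed in the flask) | [Na+].[O-]C(=O)CCCC=P(c1ccccc1)(c1ccccc1)c1ccccc1 | intermediate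
14 | (5Z)-7-[(tert-butyldimethylsilyl)oxy]hept-5-enoic acid | CC(C)(C)[Si](C)(C)OC/C=C\CCCC(=O)O | intermediate
15 | (5Z)-7-hydroxyhept-5-enoic acid (formed in the flask) | OC/C=C\CCCC(=O)O | intermediate
16 | methyl (5Z)-7-hydroxyhept-5-enoate | OC/C=C\CCCC(=O)OC | intermediate
17 | methyl (5Z)-7-iodohept-5-enoate | IC/C=C\CCCC(=O)OC | intermediate
18 | (4R)-4-[(tert-butyldimethylsilyl)oxy]cyclopent-2-en-1-one | CC(C)(C)[Si](C)(C)O[C@@H]1CC(=O)C=C1 | starting material
19 | (3R,4R)-3-{(3S,7R)-3,7-bis[(tert-butyldimethylsilyl)oxy]octyl}-4-[(tert-butyldimethylsilyl)oxy]-1-(triethylsilyloxy)cyclopent-1-ene | C[C@@H](O[Si](C)(C)C(C)(C)C)CCC[C@H](O[Si](C)(C)C(C)(C)C)CC[C@H]1[C@H](O[Si](C)(C)C(C)(C)C)CC(O[Si](CC)(CC)CC)=C1 | intermediate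
20 | lithium enolate: lithium (3R,4R)-3-{(3S,7R)-3,7-bis[(tert-butyldimethylsilyl)oxy]octyl}-4-[(tert-butyldimethylsilyl)oxy]cyclopent-1-en-1-olate (formed in the flask) | C[C@@H](O[Si](C)(C)C(C)(C)C)CCC[C@H](O[Si](C)(C)C(C)(C)C)CC[C@H]1[C@H](O[Si](C)(C)C(C)(C)C)CC(O[Li])=C1 | intermediate
21 | triphenyltin enolate: (3R,4R)-3-{(3S,7R)-3,7-bis[(tert-butyldimethylsilyl)oxy]octyl}-4-[(tert-butyldimethylsilyl)oxy]-1-(triphenylstannyloxy)cyclopent-1-ene (formed in the flask) | C[C@@H](O[Si](C)(C)C(C)(C)C)CCC[C@H](O[Si](C)(C)C(C)(C)C)CC[C@H]1[C@H](O[Si](C)(C)C(C)(C)C)CC(O[Sn](c2ccccc2)(c2ccccc2)c2ccccc2)=C1 | intermediate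
22 | methyl (5Z)-7-[(1R,2R,3R)-2-{(3S,7R)-3,7-bis[(tert-butyldimethylsilyl)oxy]octyl}-3-[(tert-butyldimethylsilyl)oxy]-5-oxocyclopentyl]hept-5-enoate | C[C@@H](O[Si](C)(C)C(C)(C)C)CCC[C@H](O[Si](C)(C)C(C)(C)C)CC[C@H]1[C@H](O[Si](C)(C)C(C)(C)C)CC(=O)[C@@H]1C/C=C\CCCC(=O)OC | intermediate
23 | methyl (5Z)-7-[(1R,2R,3R)-2-[(3S,7R)-3,7-dihydroxyoctyl]-3-hydroxy-5-oxocyclopentyl]hept-5-enoate | C[C@@H](O)CCC[C@H](O)CC[C@H]1[C@H](O)CC(=O)[C@@H]1C/C=C\CCCC(=O)OC | intermediate
24 | (5Z)-7-[(1R,2R,3R)-2-[(3S,7R)-3,7-dihydroxyoctyl]-3-hydroxy-5-oxocyclopentyl]hept-5-enoic acid | C[C@@H](O)CCC[C@H](O)CC[C@H]1[C@H](O)CC(=O)[C@@H]1C/C=C\CCCC(=O)O | target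

**Step count and risks**

Total step count: 14 (7 for bromide 10, 3 for iodide 17, 4 from the coupling onward).
Longest linear sequence: 11 steps (steps 1–7, then 11–14).

Most likely to fail:

Step 11 (the proposed new step). The allylnickel intermediate could lose the C11 silyloxy group, the bromide could homocouple, or the trans selectivity could be eroded. The fallback uses known chemistry and sets out from 10. Magnesium insertion (Mg turnings, THF, 40 °C) gives {(3S,7R)-3,7-bis[(tert-butyldimethylsilyl)oxy]octyl}magnesium bromide F1. Copper-catalysed 1,4-addition of this reagent to 18 (CuBr·SMe2 20 mol%, HMPA, Et3SiCl, THF, −78 °C) is the long-established chlorosilane-accelerated cuprate addition and enters anti to the silyloxy group. It gives the same silyl enol ether, so the route is rejoined at 19.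

Step 12. The (Z)-allylic iodide may isomerise or react sluggishly, and a slow alkylation gives the enolate time to equilibrate and eliminate the C11 silyloxy group. The fallback sets out from 19 and uses the same tin enolate 21, but with a propargylic electrophile that is more reactive and has no alkene geometry to lose. Commercial hex-5-ynoic acid is converted by its dianion (n-BuLi 2.1 equiv, THF, −78 → 0 °C) and paraformaldehyde into 7-hydroxyhept-5-ynoic acid F2. Esterification (TsOH, MeOH) gives methyl 7-hydroxyhept-5-ynoate F3, and PPh3/I2/imidazole gives methyl 7-iodohept-5-ynoate F4. Alkylation of 21 with F4 (HMPA, THF, −78 → −30 °C) gives methyl 7-[(1R,2R,3R)-2-{(3S,7R)-3,7-bis[(tert-butyldimethylsilyl)oxy]octyl}-3-[(tert-butyldimethylsilyl)oxy]-5-oxocyclopentyl]hept-5-ynoate F5. Semihydrogenation (H2 1 atm, Pd/CaCO3 poisoned with Pb(OAc)2, quinoline, cyclohexane) then makes the Z-alkene, and the route is rejoined at 22.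

Step 14. The enzyme may turn over the more polar 19-hydroxy substrate slowly, and long exposure risks dehydration of the β-hydroxy ketone. The fallback sets out from 22 and cleaves the ester chemically while the C11 oxygen is still silylated. Me3SnOH (1,2-dichloroethane, 70 °C) gives (5Z)-7-[(1R,2R,3R)-2-{(3S,7R)-3,7-bis[(tert-butyldimethylsilyl)oxy]octyl}-3-[(tert-butyldimethylsilyl)oxy]-5-oxocyclopentyl]hept-5-enoic acid F6. HF·pyridine in MeCN (0 °C → rt) then removes the three silyl groups, and the route is rejoined at the target 24.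

**Further compounds**

F1 | step 11 | {(3S,7R)-3,7-bis[(tert-butyldimethylsilyl)oxy]octyl}magnesium bromide | C[C@@H](O[Si](C)(C)C(C)(C)C)CCC[C@H](O[Si](C)(C)C(C)(C)C)CC[Mg]Br
F2 | step 12 | 7-hydroxyhept-5-ynoic acid | OCC#CCCCC(=O)O
F3 | step 12 | methyl 7-hydroxyhept-5-ynoate | OCC#CCCCC(=O)OC
F4 | step 12 | methyl 7-iodohept-5-ynoate | ICC#CCCCC(=O)OC
F5 | step 12 | methyl 7-[(1R,2R,3R)-2-{(3S,7R)-3,7-bis[(tert-butyldimethylsilyl)oxy]octyl}-3-[(tert-butyldimethylsilyl)oxy]-5-oxocyclopentyl]hept-5-ynoate | C[C@@H](O[Si](C)(C)C(C)(C)C)CCC[C@H](O[Si](C)(C)C(C)(C)C)CC[C@H]1[C@H](O[Si](C)(C)C(C)(C)C)CC(=O)[C@@H]1CC#CCCCC(=O)OC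
F6 | step 14 | (5Z)-7-[(1R,2R,3R)-2-{(3S,7R)-3,7-bis[(tert-butyldimethylsilyl)oxy]octyl}-3-[(tert-butyldimethylsilyl)oxy]-5-oxocyclopentyl]hept-5-enoic acid | C[C@@H](O[Si](C)(C)C(C)(C)C)CCC[C@H](O[Si](C)(C)C(C)(C)C)CC[C@H]1[C@H](O[Si](C)(C)C(C)(C)C)CC(=O)[C@@H]1C/C=C\CCCC(=O)O
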